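Remark on the chemistry: the carbinol carbon of 7 is a stereocentre that forms as a racemate and disappears in step 3, so the achiral target needs no stereocontrol; formaldehyde is taken as a methanol-free aqueous solution made from paraformaldehyde, which also supplies the water.

## Structural features

The target is a 1,2,4-trisubstituted benzene ring, with OCH3 at C2 and CH3 at C4, whose C1 is bonded to a fully substituted carbinol carbon. That carbon carries a free tertiary hydroxyl and two identical CH2-O-C(=O)CH(CH3)2 arms, so the side chain is a 2-arylglycerol 1,3-diisobutyrate. The arene is the only ring and there is no stereocentre, because the two arms are the same and the carbinol carbon is merely prochiral; no neighbouring stereocentres have to be related. The fragile groups are the two primary esters, which sit next to a free hydroxyl and can migrate or hydrolyse under base, and the tertiary benzylic alcohol, which the ortho methoxy and para methyl donors activate towards ionisation in strong acid. The arene poses no problem, since an iodide with all three substituents in place can be bought. The real difficulty is the tetrasubstituted benzylic carbon beside the ortho methoxy group, which must receive one oxygen and two oxygenated one-carbon arms, followed by acylation of two primary hydroxyls while the tertiary one stays free. The key step exploits the fact that this carbon is bonded to aryl C1, to a hydroxyl oxygen and to two CH2O carbons: with one arm raised to the ester oxidation level it becomes the carbene carbon of an aryl diazoacetate, and its C-OH and C-CH2OH bonds can then come from water and formaldehyde in one operation.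

## Logic of the disconnections

10 => 8 + 9. The two acyl C(=O)-O bonds to the primary oxygens are cut first. They are the most labile bonds of 10 and the ones able to migrate towards the tertiary hydroxyl, so they are best made last. Cutting both at once respects the symmetry and removes eight carbons, leaving 8 and two equivalents of 9. The forward step must distinguish the primary hydroxyls from the tertiary benzylic one, which calls for a branched acylating agent, low temperature and no nucleophilic acylation catalyst.

8 => 7. No skeletal bond is cut; one CH2OH arm is raised to the ester oxidation level. This breaks the symmetry on paper and gives the carbinol carbon the acceptor group that a stabilised carbene or ylide at that carbon needs. The demand is a hydride reduction of a hindered dihydroxy ester that spares everything else and is fast enough to precede retro-aldol loss of the CH2OH arm.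

7 => 3 + 4 + 5, through 6. Two bonds at the same carbon are cut, the carbinol C-OH bond and the carbinol C-CH2OH bond. A carbon that gains an O-H partner and a carbon electrophile in one event is a carbene carbon, so the whole oxygenated quaternary centre collapses to 3 and the two simplest sources of oxygen and of one carbon, with no protecting group. The demand is that 6 is intercepted by 4 before it tautomerises, and that the carbene prefers the O-H bond of 5 to the C-H bonds of the ortho methoxy group.

3 => 1 + 2. The bond between aryl C1 and the diazo carbon is cut. This places the disconnection at the arene, so that the substitution pattern is bought in 1, and it reaches the donor-acceptor diazo ester in one step without a separate diazo-transfer operation. The demand is a coupling that conserves the diazo group, which means room temperature and a catalyst that couples faster than it decomposes diazo compounds.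

## Other disconnections considered

Alternative 1: The cut goes through the benzene ring itself, at ring bonds C1-C2 and C5-C6, so that the arene would be built from two open-chain pieces. In the forward direction the silyl ketene acetal diene 1-methoxy-3-methyl-1-(trimethylsilyloxy)buta-1,3-diene A1 would undergo a [4+2] cycloaddition with the terminal ynone 1-[(tert-butyldimethylsilyl)oxy]but-3-yn-2-one A2. The adduct would aromatise on acidic work-up, with loss of methanol and hydrolysis of the trimethylsilyl ether, to the ortho-hydroxyaryl ketone 2-[(tert-butyldimethylsilyl)oxy]-1-(2-hydroxy-4-methylphenyl)ethan-1-one A3. In its favour, the polarised diene A1 dictates the regiochemistry, because its CH2 terminus bonds to the beta carbon of A2. Ortho oxygen, para methyl and the acyl carbon would therefore arrive in the right places in one pericyclic event, and one oxygenated arm is already attached in A3. Against it here, the ring that it builds can be bought fully substituted. After A3 the phenol would still have to be methylated, the second arm attached to the ketone carbon (for example by methylenation and dihydroxylation), the silyl ether removed and the diol acylated. Both A1 and the sensitive ynone A2 would have to be prepared first. In comparison, the cycloaddition should be at least as predictable as the carbene trapping and it avoids diazo compounds, so on mechanistic reliability and on hazard it is the equal or the better of the chosen plan. Structurally it is the weaker plan, because it leaves the quaternary carbinol carbon unmade, and in step economy it is clearly behind, needing roughly twice as many steps.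

Alternative 2: The target is read as an oxidised benzofuran. The cuts are the carbinol C-OH bond and a C-O bond at the neighbouring arm carbon, with the ortho oxygen tied into the furan ring. In the forward direction OsO4-catalysed syn-dihydroxylation, with N-methylmorpholine N-oxide as the oxidant, would be applied to the C2=C3 bond of (6-methyl-1-benzofuran-3-yl)methyl 2-methylpropanoate A4. It would give the racemic cis lactol (2,3-dihydroxy-6-methyl-2,3-dihydro-1-benzofuran-3-yl)methyl 2-methylpropanoate A5. In its favour, the tertiary C-O bond would form with complete regiocontrol at the most alkene-like bond of A4, one isobutyrate is already in place, and no diazo compound is needed. Against it here, osmylation of the furan double bond of A4 costs aromatic stabilisation and is expected to be slow. A5 is the cyclic hemiacetal of an alpha-hydroxy aldehyde and would have to be opened and reduced. The liberated phenol would then have to be methylated with base in the presence of an ester and free hydroxyls, which invites acyl migration and hydrolysis, and a second acylation would still follow. A4 itself is not a commercial compound and would need several steps. In comparison, both plans make the tertiary C-O bond in a catalytic metal-mediated step, and the mechanism of dihydroxylation is the better understood, so on that point the alternative is the equal or slightly the better. The cis relationship in A5 and the differentiation of the two arms bring nothing, because the arms of the target are identical, and in step economy this plan is clearly the worse.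

Alternative 3: Both bonds from the carbinol carbon to its CH2 groups are cut, which takes the target back to a benzoate ester and two hydroxymethyl anion equivalents. In the forward direction methyl 2-methoxy-4-methylbenzoate A6 would take up two equivalents of the CeCl3-activated Grignard reagent [(isopropoxydimethylsilyl)methyl]magnesium chloride A7. The product would be 2-(2-methoxy-4-methylphenyl)-1,3-bis[isopropoxy(dimethyl)silyl]propan-2-ol A8. Tamao oxidation of both C-Si bonds of A8 (H2O2, KF, KHCO3) would then lead to 8, and acylation with 9 would follow as in the chosen route. In its favour, the twofold addition to A6 mirrors the symmetry of the target, no stereocentre is ever formed, and neither a diazo compound nor a precious metal is needed. A6 can be bought and A7 is a well-established hydroxymethyl anion equivalent. The target would be reached in three steps from A6, one fewer than in the chosen plan, so on step economy and on hazard this alternative is the better. Against it here, after the first addition of A7 enolisation at the acidic alpha-silyl CH2 position competes with the second addition, which the ortho methoxy group slows further. A8 is a double beta-hydroxysilane at an electron-rich tertiary benzylic centre, so Peterson elimination, triggered by acid, base, silica or fluoride, would compete during isolation and during the oxidation. In comparison, both plans converge on 8 and are structurally equal. The chosen plan installs the tertiary oxygen and one arm in a single catalytic step whose main failure mode, plain O-H insertion, leaves the skeleton intact, whereas the elimination from A8 would destroy one arm irreversibly. That difference in mechanistic risk, and not the step count, is the reason for preferring the carbene route.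

Key step: step 2

## Route

Step 1
Reactants: 1 1-iodo-2-methoxy-4-methylbenzene; 2 ethyl diazoacetate
Product: 3 ethyl 2-diazo-2-(2-methoxy-4-methylphenyl)acetate
Conditions: Pd(PPh3)4 (5 mol %), Ag2CO3 (0.5 equiv), Et3N (1.3 equiv), 2 (1.3 equiv, commercial solution in toluene), toluene, rt, dark
Reagents that add atoms: none
Why: Palladium-catalysed cross-coupling of an aryl iodide with the C-H bond of an acceptor diazo ester: oxidative addition of zerovalent palladium into the C-I bond of 1, Ag2CO3-assisted exchange of iodide for the deprotonated diazoacetate and reductive elimination all proceed at room temperature, where loss of N2 at palladium is slow, so the diazo group should be retained. Reagent 2 is handled only as its dilute commercial solution and 3 is a donor-acceptor diazo ester that can be chromatographed without heating, which keeps the hazard of the diazo chemistry low.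

Step 2
Reactants: 3 ethyl 2-diazo-2-(2-methoxy-4-methylphenyl)acetate; 4 formaldehyde; 5 water
Product: 7 racemic ethyl 2,3-dihydroxy-2-(2-methoxy-4-methylphenyl)propanoate, via oxonium ylide 6 (not isolated)
Conditions: Rh2(OAc)4 (2 mol %), methanol-free aqueous HCHO (10 equiv), EtOAc, 60 °C, slow addition of 3 by syringe pump
Reagents that add atoms: none
Why: Rh2(OAc)4, a divalent rhodium carboxylate dimer, decomposes 3 with loss of N2 to an electrophilic Rh2(OAc)4-bound donor-acceptor carbene, and 5 adds through oxygen to the carbene carbon to give oxonium ylide 6. The nucleophilic carbon of 6, stabilised by the aryl ring and the ester, should add to the free carbonyl form of 4 in an aldol-type step before the 1,2-proton shift that would end in plain O-H insertion, so that the C-OH bond and the C-CH2OH bond form on the same carbon. The closest known reaction type is the Rh2(OAc)4-catalysed three-component coupling of aryl diazoacetates with water or alcohols and aryl aldehydes or imines, of which formaldehyde is a smaller and less documented acceptor. No ring is closed. The new carbinol stereocentre arises with an achiral catalyst and is therefore racemic, which is acceptable because step 3 makes its two carbon arms identical. The step needs chemoselectivity for aldol trapping over proton transfer, and for O-H capture over insertion into the C-H bonds of the ortho methoxy group or carbene dimerisation. These are secured by the lifetime of the aryl- and ester-stabilised ylide, by a large excess of the smallest and most electrophilic aldehyde, by the low reactivity of methyl C-H bonds towards this carbene, by slow addition of 3 and by the absence of methanol as a competing O-H donor.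

Step 3
Reactants: 7 racemic ethyl 2,3-dihydroxy-2-(2-methoxy-4-methylphenyl)propanoate
Product: 8 2-(2-methoxy-4-methylphenyl)propane-1,2,3-triol
Conditions: LiBH4 (2.5 equiv), THF, 0 °C to rt; then MeOH, aqueous NH4Cl
Reagents that add atoms: none
Why: Ester reduction by LiBH4, which the neighbouring hydroxyl groups accelerate through alkoxyborohydride formation and lithium chelation; the aryl ring, the methyl ether and the tertiary alcohol are inert to this reagent, which is also safer to handle than LiAlH4. The stereocentre of 7 disappears because both carbon arms become CH2OH.

Step 4
Reactants: 8 2-(2-methoxy-4-methylphenyl)propane-1,2,3-triol; 9 isobutyryl chloride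
Product: 10 2-hydroxy-2-(2-methoxy-4-methylphenyl)propane-1,3-diyl bis(2-methylpropanoate)
Conditions: 9 (2.1 equiv), pyridine (3 equiv), CH2Cl2, -20 to 0 °C
Reagents that add atoms: none
Why: Nucleophilic acyl substitution (O-acylation) by the two primary hydroxyls; the tertiary benzylic hydroxyl, flanked by the ortho-substituted ring and two CH2 groups, should not react with a branched acyl chloride at low temperature in the absence of a nucleophilic catalyst such as DMAP. Pyridine takes up the HCl, so the acid-sensitive benzylic carbinol is not exposed to it.

## Compound list

1 | 1-iodo-2-methoxy-4-methylbenzene | COc1cc(C)ccc1I | starting material
2 | ethyl diazoacetate | CCOC(=O)C=[N+]=[N-] | starting material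
3 | ethyl 2-diazo-2-(2-methoxy-4-methylphenyl)acetate | CCOC(=O)C(=[N+]=[N-])c1ccc(C)cc1OC | intermediate
4 | formaldehyde (used as a methanol-free aqueous solution) | C=O | starting material
5 | water | O | starting material
6 | oxonium ylide (adduct of water to the carbene carbon derived from 3, drawn without the metal) | CCOC(=O)[C-]([OH2+])c1ccc(C)cc1OC | intermediate
7 | racemic ethyl 2,3-dihydroxy-2-(2-methoxy-4-methylphenyl)propanoate | CCOC(=O)C(O)(CO)c1ccc(C)cc1OC | intermediate
8 | 2-(2-methoxy-4-methylphenyl)propane-1,2,3-triol (achiral) | COc1cc(C)ccc1C(O)(CO)CO | intermediate
9 | isobutyryl chloride (2-methylpropanoyl chloride) | CC(C)C(Cl)=O | starting material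
10 | 2-hydroxy-2-(2-methoxy-4-methylphenyl)propane-1,3-diyl bis(2-methylpropanoate) (achiral) | COc1cc(C)ccc1C(O)(COC(=O)C(C)C)COC(=O)C(C)C | target

## Step count and risk

Total steps: 4. Longest linear sequence: 4 steps (1 to 3 to 7 to 8 to 10).

Least certain, in this order: step 2 (the key step), then steps 1, 3 and 4.

At step 2 the most likely failure is that the 1,2-proton shift within 6 outruns its addition to 4. In water most of 4 is present as its hydrate, and only the small free-carbonyl fraction can act as acceptor. Carbene-carbene coupling is a second loss if 3 is allowed to accumulate. The fallback gives up the carbene assembly of the carbinol carbon and sets out from 1. Iodine-magnesium exchange with i-PrMgCl·LiCl in THF at -20 °C should give (2-methoxy-4-methylphenyl)magnesium chloride F1. This is added without isolation to commercially available 2,2-dimethyl-1,3-dioxan-5-one in the presence of LaCl3·2LiCl, which suppresses enolisation of the ketone. The addition should give 5-(2-methoxy-4-methylphenyl)-2,2-dimethyl-1,3-dioxan-5-ol F2. Removal of the acetonide with 80 % aqueous acetic acid at room temperature then liberates the triol, and the fallback comes back to the route at 8.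

At step 1 the risk is that zerovalent palladium decomposes the diazo compound, so that carbene formation and dimerisation of 2 overtake the coupling. The ortho methoxy group slows the exchange at palladium and makes this competition less favourable than for unhindered aryl iodides. The fallback avoids 2 altogether and sets out from 1. Iodine-lithium exchange with n-BuLi in THF at -78 °C should give (2-methoxy-4-methylphenyl)lithium F3. This is transferred cold into excess diethyl oxalate at -78 °C to give ethyl 2-(2-methoxy-4-methylphenyl)-2-oxoacetate F4. Condensation with p-toluenesulfonylhydrazide in EtOH at 60 °C gives ethyl 2-(2-methoxy-4-methylphenyl)-2-[2-(4-methylbenzenesulfonyl)hydrazinylidene]acetate F5 as a mixture of C=N isomers. Bamford-Stevens elimination of sulfinate with DBU in CH2Cl2 at room temperature then gives the diazo ester, and the fallback comes back to the route at 3.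

At step 3 the alkoxide of the beta-hydroxy ester may undergo retro-aldol loss of the hydroxymethyl arm before hydride is delivered. The polar triol may also stay bound as borate esters and be lost on aqueous work-up. The fallback masks the diol and sets out from 7. Acetonide formation with 2,2-dimethoxypropane and PPTS in acetone should give racemic ethyl 4-(2-methoxy-4-methylphenyl)-2,2-dimethyl-1,3-dioxolane-4-carboxylate F6, which has no free alkoxide and cannot fragment. Reduction with LiBH4 in THF-MeOH gives racemic [4-(2-methoxy-4-methylphenyl)-2,2-dimethyl-1,3-dioxolan-4-yl]methanol F7, which is easily extracted. Hydrolysis of the acetonide with 80 % aqueous acetic acid at room temperature comes back to the route at 8.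

At step 4 the second acylation may stall at the monoester stage, or prolonged exposure to base and excess acyl chloride may cause acyl transfer onto the tertiary oxygen. The fallback replaces chemical acylation by an enzymatic transesterification and sets out from 8. Immobilised Candida antarctica lipase B with vinyl isobutyrate in tert-butyl methyl ether at 40 °C acylates primary hydroxyls under neutral conditions and does not accept tertiary alcohols. It should lead directly to 10 without any new intermediate.

## Further compounds

F1 | step 2 | (2-methoxy-4-methylphenyl)magnesium chloride | COc1cc(C)ccc1[Mg]Cl
F2 | step 2 | 5-(2-methoxy-4-methylphenyl)-2,2-dimethyl-1,3-dioxan-5-ol | COc1cc(C)ccc1C1(O)COC(C)(C)OC1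
F3 | step 1 | (2-methoxy-4-methylphenyl)lithium | COc1cc(C)ccc1[Li]
F4 | step 1 | ethyl 2-(2-methoxy-4-methylphenyl)-2-oxoacetate | CCOC(=O)C(=O)c1ccc(C)cc1OC
F5 | step 1 | ethyl 2-(2-methoxy-4-methylphenyl)-2-[2-(4-methylbenzenesulfonyl)hydrazinylidene]acetate (mixture of C=N isomers) | CCOC(=O)C(=NNS(=O)(=O)c1ccc(C)cc1)c1ccc(C)cc1OC
F6 | step 3 | racemic ethyl 4-(2-methoxy-4-methylphenyl)-2,2-dimethyl-1,3-dioxolane-4-carboxylate | CCOC(=O)C1(COC(C)(C)O1)c1ccc(C)cc1OC
F7 | step 3 | racemic [4-(2-methoxy-4-methylphenyl)-2,2-dimethyl-1,3-dioxolan-4-yl]methanol | COc1cc(C)ccc1C1(CO)COC(C)(C)O1
F0 | step 4 | none | none
A1 | alternative 1 | 1-methoxy-3-methyl-1-(trimethylsilyloxy)buta-1,3-diene | C=C(C)C=C(OC)O[Si](C)(C)C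
A2 | alternative 1 | 1-[(tert-butyldimethylsilyl)oxy]but-3-yn-2-one | C#CC(=O)CO[Si](C)(C)C(C)(C)C
A3 | alternative 1 | 2-[(tert-butyldimethylsilyl)oxy]-1-(2-hydroxy-4-methylphenyl)ethan-1-one | Cc1ccc(C(=O)CO[Si](C)(C)C(C)(C)C)c(O)c1
A4 | alternative 2 | (6-methyl-1-benzofuran-3-yl)methyl 2-methylpropanoate | CC(C)C(=O)OCc1coc2cc(C)ccc12
A5 | alternative 2 | racemic cis-(2,3-dihydroxy-6-methyl-2,3-dihydro-1-benzofuran-3-yl)methyl 2-methylpropanoate | CC(C)C(=O)OC[C@]1(O)[C@@H](O)Oc2cc(C)ccc21
A6 | alternative 3 | methyl 2-methoxy-4-methylbenzoate | COC(=O)c1ccc(C)cc1OC
A7 | alternative 3 | [(isopropoxydimethylsilyl)methyl]magnesium chloride | CC(C)O[Si](C)(C)C[Mg]Cl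
A8 | alternative 3 | 2-(2-methoxy-4-methylphenyl)-1,3-bis[isopropoxy(dimethyl)silyl]propan-2-ol | COc1cc(C)ccc1C(O)(C[Si](C)(C)OC(C)C)C[Si](C)(C)OC(C)C
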